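The route rests on the cis-1,2-disubstituted 3,3-dimethylcyclopropane of the target (two ring CH carbons plus CMe2). One CH carries the CH2 of the 3-oxobutyl chain and the other carries the ketone α-CH of the cyclopentanone, and this array is the skeleton of bicyclic lactone 6.
Lactone 6 (cyclopropane and γ-lactone, closed together and first) comes from prenyl diazoacetate 5 by catalytic enantioselective intramolecular cyclopropanation. Its C=O carbon becomes the first chain carbon (lactol, Wittig) and its OCH2 carbon becomes the ketone α-carbon (oxidation, one-carbon homologation to acid 16).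
The cyclopentanone (closed last) is cut at C(=O)–CH2 (Rh hydroacylation of 4-pentenal 36) and at the α-CH–quaternary C bond (Ireland–Claisen rearrangement of ester 30, made from acid 16 and allylic alcohol 29).
Alcohol 29 comes from L-leucine: OH replaces NH2 with retention, aryl replaces OTf with inversion (benzylic centre), then alkyne formation and syn-carboalumination give the E-alkene.
The arene travels as its trimethyl ether; the two formyl groups and the three free phenols are installed last.
Key step: step 4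

Remarks: Ar = 2,4,6-trimethoxyphenyl. Rh2(5R-MEPY)4 = dirhodium tetrakis[methyl (5R)-2-oxopyrrolidine-5-carboxylate]. DMP = Dess–Martin periodinane. dppe = Ph2PCH2CH2PPh2. nbd = norbornadiene. Reagents without a number are commercial.
Assumption: the (5R) ligand series is taken to deliver (1R,5S)-6; if the sense were the reverse, the (5S) catalyst would be used.

Step 1
Reactants: 1 3-methylbut-2-en-1-ol (prenol); 2 diketene
Product: 3 3-methylbut-2-en-1-yl 3-oxobutanoate
Conditions: NaOAc (cat.), THF, reflux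
Reagents that add atoms: none
Why: Acetoacetylation, in which the alcohol opens the strained β-lactone of diketene at its acyl carbon under mild base catalysis; no stereocentre is involved.

Step 2
Reactants: 3 3-methylbut-2-en-1-yl 3-oxobutanoate
Product: 4 3-methylbut-2-en-1-yl 2-diazo-3-oxobutanoate
Conditions: 4-acetamidobenzenesulfonyl azide, Et3N, MeCN, rt
Reagents that add atoms: 4-acetamidobenzenesulfonyl azide, CC(=O)Nc1ccc(cc1)S(=O)(=O)N=[N+]=[N-]
Why: Regitz diazo transfer, in which the enolate of the 1,3-dicarbonyl unit attacks the terminal nitrogen of the sulfonyl azide and the adduct collapses to the diazo compound and the sulfonamide.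

Step 3
Reactants: 4 3-methylbut-2-en-1-yl 2-diazo-3-oxobutanoate
Product: 5 3-methylbut-2-en-1-yl diazoacetate
Conditions: LiOH (aq), MeCN/H2O, rt
Reagents that add atoms: none
Why: Deacylation (retro-Claisen type cleavage), in which hydroxide adds to the more electrophilic ketone carbonyl and the stabilised diazoacetate anion leaves, while the ester, deactivated by the diazo group, stays intact.

Step 4
Reactants: 5 3-methylbut-2-en-1-yl diazoacetate
Product: 6 (1R,5S)-6,6-dimethyl-3-oxabicyclo[3.1.0]hexan-2-one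
Conditions: Rh2(5R-MEPY)4 (0.5 mol %), CH2Cl2, reflux, 5 added by syringe pump over 24–30 h
Reagents that add atoms: none
Why: The divalent-rhodium carboxamidate binds the diazo carbon of 5, N2 leaves, and the electrophilic rhodium carbenoid adds in one concerted, asynchronous step to the tethered trisubstituted alkene, forming the bonds from the carbenoid CH to the alkene CH and to CMe2 (closest known reaction type: dirhodium-carboxamidate-catalysed enantioselective intramolecular cyclopropanation of allylic diazoacetates). The cyclopropane closes by [2+1] addition, and the γ-lactone closes in the same event because the C(=O)–O–CH2 tether already joins the carbenoid carbon to the alkene CH, giving the five-membered ring of the bicyclo[3.1.0] system. The two new stereocentres (C1 and C5 of 6) are held cis to each other by the short tether, since a trans-fused bicyclo[3.1.0]hexane is out of reach, and their absolute sense is set by the four chiral pyrrolidone-carboxylate ligands, whose ester groups leave only one orientation of the alkene open towards the carbenoid. The step needs enantioface selectivity on an achiral alkene and chemoselectivity for cyclopropanation over carbene dimerisation and allylic C–H insertion; the electron-rich prenyl alkene, the tamed carboxamidate carbenoid and slow addition at high dilution should secure both. CMe2 is not stereogenic, so no further isomer can arise.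

Step 5
Reactants: 6 (1R,5S)-6,6-dimethyl-3-oxabicyclo[3.1.0]hexan-2-one
Product: 7 (1R,5S)-6,6-dimethyl-3-oxabicyclo[3.1.0]hexan-2-ol (anomer mixture)
Conditions: i-Bu2AlH (1.05 equiv), CH2Cl2, −78 °C
Reagents that add atoms: none
Why: Partial lactone reduction, in which the tetrahedral aluminium lactolate survives at −78 °C until work-up, so reduction stops at the lactol and never reaches the achiral (meso) diol; the ring stereocentres are untouched and the anomeric centre is of no consequence.

Step 6
Reactants: 7 (1R,5S)-6,6-dimethyl-3-oxabicyclo[3.1.0]hexan-2-ol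
Product: 8 (3E)-4-[(1R,3S)-3-(hydroxymethyl)-2,2-dimethylcyclopropyl]but-3-en-2-one
Conditions: Ph3P=CHC(O)CH3, THF, 50 °C
Reagents that add atoms: 1-(triphenylphosphoranylidene)propan-2-one, CC(=O)C=P(c1ccccc1)(c1ccccc1)c1ccccc1
Why: Wittig olefination of the open hydroxy aldehyde tautomer with a stabilised ylide should give the E-enone; no base is added, the temperature is kept moderate and 8 is reduced at once, so that oxa-Michael closure of the cis-CH2OH group and thermal hydrogen shift of the cis-vinylcyclopropane do not set in.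

Step 7
Reactants: 8 (3E)-4-[(1R,3S)-3-(hydroxymethyl)-2,2-dimethylcyclopropyl]but-3-en-2-one
Product: 9 4-[(1R,3S)-3-(hydroxymethyl)-2,2-dimethylcyclopropyl]butan-2-one
Conditions: Cu(OAc)2·H2O (3 mol %), 1,2-(Ph2P)2C6H4 (3 mol %), (EtO)2MeSiH, t-BuOH, toluene, 0 °C → rt; aq. NH4F work-up
Reagents that add atoms: none
Why: Copper hydride conjugate reduction delivers hydride as a two-electron nucleophile to the β-carbon and t-BuOH protonates the copper enolate, so no radical or cation arises next to the cyclopropane (as it could with H2 on Pd or with dissolving metals) and the ring stays closed.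

Step 8
Reactants: 9 4-[(1R,3S)-3-(hydroxymethyl)-2,2-dimethylcyclopropyl]butan-2-one
Product: 10 {(1S,3R)-2,2-dimethyl-3-[2-(2-methyl-1,3-dioxolan-2-yl)ethyl]cyclopropyl}methanol
Conditions: HOCH2CH2OH, pyridinium tosylate (cat.), benzene, reflux, Dean–Stark trap
Reagents that add atoms: ethane-1,2-diol, OCCO
Why: Acid-catalysed ketalisation with azeotropic removal of water masks the methyl ketone against the ylide, enolate and hydride steps ahead, and the weak acid should not ionise the cyclopropylcarbinol.

Step 9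
Reactants: 10 {(1S,3R)-2,2-dimethyl-3-[2-(2-methyl-1,3-dioxolan-2-yl)ethyl]cyclopropyl}methanol
Product: 11 (1S,3R)-2,2-dimethyl-3-[2-(2-methyl-1,3-dioxolan-2-yl)ethyl]cyclopropane-1-carbaldehyde
Conditions: DMP, NaHCO3, CH2Cl2, 0 °C → rt
Reagents that add atoms: none
Why: Dess–Martin oxidation under buffered, non-basic conditions should give the cis-cyclopropanecarbaldehyde without epimerisation at the ring carbon, whose enolisation is in any case disfavoured by ring strain.

Step 10
Reactants: 11 (1S,3R)-2,2-dimethyl-3-[2-(2-methyl-1,3-dioxolan-2-yl)ethyl]cyclopropane-1-carbaldehyde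
Product: 12 2-{2-[(1R,3S)-3-ethenyl-2,2-dimethylcyclopropyl]ethyl}-2-methyl-1,3-dioxolane
Conditions: Ph3PCH3Br, KOt-Bu, THF, 0 °C
Reagents that add atoms: methyltriphenylphosphonium bromide, C[P+](c1ccccc1)(c1ccccc1)c1ccccc1.[Br-]
Why: Wittig methylenation adds the carbon that will become the ring carbonyl, and the aldehyde is attacked by the ylide faster than it is deprotonated, so the cis relationship is kept.

Step 11
Reactants: 12 2-{2-[(1R,3S)-3-ethenyl-2,2-dimethylcyclopropyl]ethyl}-2-methyl-1,3-dioxolane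
Product: 14 2-{(1S,3R)-2,2-dimethyl-3-[2-(2-methyl-1,3-dioxolan-2-yl)ethyl]cyclopropyl}ethan-1-ol, via B-alkyl-9-BBN adduct 13 (not isolated)
Conditions: 9-BBN, THF, 0 °C → rt; NaOH, H2O2, 0 °C
Reagents that add atoms: hydrogen peroxide, OO
Why: Anti-Markovnikov hydroboration–oxidation, in which the bulky borane places boron on the terminal carbon away from the ring, so no cyclopropylcarbinyl boron species forms, and basic peroxide leaves the ketal alone.

Step 12
Reactants: 14 2-{(1S,3R)-2,2-dimethyl-3-[2-(2-methyl-1,3-dioxolan-2-yl)ethyl]cyclopropyl}ethan-1-ol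
Product: 16 {(1S,3R)-2,2-dimethyl-3-[2-(2-methyl-1,3-dioxolan-2-yl)ethyl]cyclopropyl}acetic acid, via homologous aldehyde 15 (not isolated)
Conditions: TEMPO (cat.), NaOCl (cat.), NaClO2, MeCN/phosphate buffer pH 6.7, 35 °C
Reagents that add atoms: sodium chlorite, [Na+].[O-]Cl=O
Why: TEMPO/chlorite oxidation near neutral pH takes the primary alcohol through the aldehyde to the acid without any acid strong enough to cleave the ketal.

Step 13
Reactants: 17 L-leucine
Product: 18 (2S)-2-hydroxy-4-methylpentanoic acid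
Conditions: NaNO2, 1 M H2SO4, H2O, 0 °C → rt
Reagents that add atoms: water, O
Why: Diazotisation of an α-amino acid, in which the carboxylate displaces N2 to give an α-lactone that water opens; the two inversions add up to retention, so the (S) centre of L-leucine is kept.

Step 14
Reactants: 18 (2S)-2-hydroxy-4-methylpentanoic acid
Product: 19 tert-butyl (2S)-2-hydroxy-4-methylpentanoate
Conditions: Cl3CC(=NH)Ot-Bu, CH2Cl2/cyclohexane, rt
Reagents that add atoms: tert-butyl 2,2,2-trichloroacetimidate, CC(C)(C)OC(=N)C(Cl)(Cl)Cl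
Why: tert-Butyl transfer from the imidate, which the carboxylic acid itself activates by protonation, gives the bulky ester that shields the carbonyl from the Grignard reagent; the stereocentre takes no part.

Step 15
Reactants: 19 tert-butyl (2S)-2-hydroxy-4-methylpentanoate
Product: 20 tert-butyl (2S)-4-methyl-2-(trifluoromethylsulfonyloxy)pentanoate
Conditions: Tf2O, 2,6-lutidine, CH2Cl2, −78 → 0 °C
Reagents that add atoms: trifluoromethanesulfonic anhydride, FC(F)(F)S(=O)(=O)OS(=O)(=O)C(F)(F)F
Why: O-Sulfonylation with a hindered, non-nucleophilic base leaves the C–O bond and thus the (S) configuration untouched, and the adjacent ester suppresses ionisation of the triflate.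

Step 16
Reactants: 20 tert-butyl (2S)-4-methyl-2-(trifluoromethylsulfonyloxy)pentanoate; 21 2-bromo-1,3,5-trimethoxybenzene
Product: 23 tert-butyl (2S)-4-methyl-2-(2,4,6-trimethoxyphenyl)pentanoate, via 2,4,6-trimethoxyphenylmagnesium bromide 22 (not isolated)
Conditions: 21, Mg, THF, reflux; ZnCl2 (10 mol %), then 20, THF, 0 °C → rt
Reagents that add atoms: none
Why: Proposed new method: ZnCl2 and three equivalents of 22 should form the triarylzincate Ar3ZnMgBr, a soft carbon nucleophile of low basicity that attacks the triflate-bearing carbon from the rear (SN2, accelerated by overlap with the ester π* orbital and by magnesium binding to the leaving group), so that (S)-20 gives the aryl ester with inversion, which keeps the descriptor (S) only because the priorities change; aryl transfer leaves Ar2Zn, which 22 recharges; the closest known reaction type is the zinc-catalysed coupling of alkyl Grignard reagents with α-triflyloxy esters, which runs with clean inversion, and what is new is the sp2, doubly ortho-substituted nucleophile.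

Step 17
Reactants: 23 tert-butyl (2S)-4-methyl-2-(2,4,6-trimethoxyphenyl)pentanoate
Product: 24 (2S)-4-methyl-2-(2,4,6-trimethoxyphenyl)pentan-1-ol
Conditions: i-Bu2AlH (3 equiv), CH2Cl2, −78 → 0 °C
Reagents that add atoms: none
Why: Aluminium hydride reduction of the ester under non-basic conditions should give the primary alcohol without enolisation of the α-aryl ester.

Step 18
Reactants: 24 (2S)-4-methyl-2-(2,4,6-trimethoxyphenyl)pentan-1-ol
Product: 25 (2S)-4-methyl-2-(2,4,6-trimethoxyphenyl)pentanal
Conditions: DMP, NaHCO3, CH2Cl2, 0 °C; used at once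
Reagents that add atoms: none
Why: Dess–Martin oxidation is neutral and fast, so the α-aryl aldehyde, whose twisted electron-rich aryl group lends the α-hydrogen little extra acidity, should not racemise.

Step 19
Reactants: 25 (2S)-4-methyl-2-(2,4,6-trimethoxyphenyl)pentanal
Product: 26 1,3,5-trimethoxy-2-[(3R)-5-methylhex-1-yn-3-yl]benzene
Conditions: Me3SiCHN2, n-BuLi, THF, −78 °C; then 25, −78 → 0 °C
Reagents that add atoms: (trimethylsilyl)diazomethane, C[Si](C)(C)C=[N+]=[N-]
Why: Colvin rearrangement (Seyferth–Gilbert type homologation), in which the lithiated silyldiazomethane adds to the aldehyde at −78 °C faster than it deprotonates it, loss of silanolate and N2 gives an alkylidene carbene, and a 1,2-hydrogen shift gives the terminal alkyne with the benzylic centre spatially unchanged (the descriptor becomes R by priority change).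

Step 20
Reactants: 26 1,3,5-trimethoxy-2-[(3R)-5-methylhex-1-yn-3-yl]benzene
Product: 29 (2E,4R)-3,6-dimethyl-4-(2,4,6-trimethoxyphenyl)hept-2-en-1-ol, via (E)-alkenyldimethylalane 27 (not isolated), via lithium alkenylalanate 28 (not isolated)
Conditions: Me3Al, Cp2ZrCl2 (0.25 equiv), CH2Cl2, 0 °C → rt; excess Me3Al removed in vacuo; THF, n-BuLi, −78 °C; (CH2O)n, −78 °C → rt
Reagents that add atoms: trimethylaluminium, C[Al](C)C; formaldehyde (as paraformaldehyde), C=O
Why: Negishi zirconium-catalysed carboalumination adds methyl and aluminium syn across the alkyne with the metal on the terminal carbon, and the alanate takes up formaldehyde with retention, which fixes the E geometry (benzylic carbon trans to CH2OH); n-BuLi is consumed by the alane, so the benzylic C–H is not touched.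

Step 21
Reactants: 16 {(1S,3R)-2,2-dimethyl-3-[2-(2-methyl-1,3-dioxolan-2-yl)ethyl]cyclopropyl}acetic acid; 29 (2E,4R)-3,6-dimethyl-4-(2,4,6-trimethoxyphenyl)hept-2-en-1-ol
Product: 30 (2E,4R)-3,6-dimethyl-4-(2,4,6-trimethoxyphenyl)hept-2-en-1-yl {(1S,3R)-2,2-dimethyl-3-[2-(2-methyl-1,3-dioxolan-2-yl)ethyl]cyclopropyl}acetate
Conditions: DCC, DMAP (cat.), CH2Cl2, 0 °C → rt
Reagents that add atoms: none
Why: Steglich esterification joins the two fragments under neutral conditions without touching any stereocentre.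

Step 22
Reactants: 30 (2E,4R)-3,6-dimethyl-4-(2,4,6-trimethoxyphenyl)hept-2-en-1-yl {(1S,3R)-2,2-dimethyl-3-[2-(2-methyl-1,3-dioxolan-2-yl)ethyl]cyclopropyl}acetate
Product: 34 (2R,3R,4R)-2-{(1R,3R)-2,2-dimethyl-3-[2-(2-methyl-1,3-dioxolan-2-yl)ethyl]cyclopropyl}-3-ethenyl-3,6-dimethyl-4-(2,4,6-trimethoxyphenyl)heptanoic acid, via lithium ester enolate 31 (not isolated), via (Z)-trimethylsilyl ketene acetal 32 (not isolated), via trimethylsilyl ester 33 (not isolated)
Conditions: LiN(i-Pr)2 (1.2 equiv), THF/DMPU 4:1, −78 °C; Me3SiCl, −78 °C → rt, then 60 °C; aq. NaH2PO4 work-up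
Reagents that add atoms: none
Why: Ireland–Claisen rearrangement, in which THF/DMPU should give the enolate and ketene acetal with the cyclopropyl group cis to OSi, so that the chair transition state carries both large groups (cyclopropyl on the enolate carbon, arylalkyl group on the E-alkene terminus) equatorially and sets the α-carbon and the quaternary carbon in the relative sense needed (cyclopropyl trans to the arylalkyl group in the later ring); the alkene face is chosen by the benzylic centre in a staggered arrangement with the aryl group anti to the incoming carbon, its hydrogen outside next to the axial methyl and the cyclopropyl group, and the isobutyl group inside next to the vinylic hydrogen, which leads to the (3R,4R) relationship.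

Step 23
Reactants: 34 the heptanoic acid from step 22
Product: 35 (2R,3R,4R)-2-{(1R,3R)-2,2-dimethyl-3-[2-(2-methyl-1,3-dioxolan-2-yl)ethyl]cyclopropyl}-3-ethenyl-3,6-dimethyl-4-(2,4,6-trimethoxyphenyl)heptan-1-ol
Conditions: LiAlH4, THF, 0 °C → reflux
Reagents that add atoms: none
Why: Hydride reduction of the hindered carboxylic acid spares the ketal, the vinyl group, the cyclopropane and the aryl ethers.

Step 24
Reactants: 35 the heptan-1-ol from step 23
Product: 36 (2R,3R,4R)-2-{(1R,3R)-2,2-dimethyl-3-[2-(2-methyl-1,3-dioxolan-2-yl)ethyl]cyclopropyl}-3-ethenyl-3,6-dimethyl-4-(2,4,6-trimethoxyphenyl)heptanal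
Conditions: DMP, NaHCO3, CH2Cl2, 0 °C → rt
Reagents that add atoms: none
Why: Dess–Martin oxidation copes with neopentyl-type alcohols and is neutral, and any slight epimerisation at the α-carbon is put right after ring closure.

Step 25
Reactants: 36 the 4-pentenal-type aldehyde from step 24
Product: 37 (2R,3R)-2-{(1R,3R)-2,2-dimethyl-3-[2-(2-methyl-1,3-dioxolan-2-yl)ethyl]cyclopropyl}-3-methyl-3-[(1R)-3-methyl-1-(2,4,6-trimethoxyphenyl)butyl]cyclopentan-1-one
Conditions: [Rh(nbd)(dppe)]BF4 (10 mol %; H2 for 5 min, then Ar purge), CH2Cl2, rt → 40 °C; then DBU (0.2 equiv), CH2Cl2, rt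
Reagents that add atoms: none
Why: Intramolecular alkene hydroacylation of a 4-pentenal, in which monovalent rhodium inserts into the formyl C–H bond, the vinyl group inserts into Rh–H to give the six-membered acyl metallacycle and reductive elimination closes the C(=O)–CH2 bond of the five-membered ring, helped by the quaternary carbon (Thorpe–Ingold effect); no stereocentre is made, and DBU lets the ketone α-carbon settle with the cyclopropyl group trans to the bulky arylalkyl group, which is the target configuration.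

Step 26
Reactants: 37 the ketal-protected cyclopentanone from step 25
Product: 38 (2R,3R)-2-[(1R,3R)-2,2-dimethyl-3-(3-oxobutyl)cyclopropyl]-3-methyl-3-[(1R)-3-methyl-1-(2,4,6-trimethoxyphenyl)butyl]cyclopentan-1-one
Conditions: 1 M HCl/THF 1:4, rt
Reagents that add atoms: water, O
Why: Dilute-acid hydrolysis of the dioxolane leaves the alkyl-substituted cyclopropane intact, and freeing the ketone now prevents the ketal from turning into a formylatable enol ether under TiCl4 in the next step.

Step 27
Reactants: 38 the trimethoxyaryl diketone from step 26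
Product: 40 5-{(1R)-1-[(1R,2R)-2-[(1R,3R)-2,2-dimethyl-3-(3-oxobutyl)cyclopropyl]-1-methyl-3-oxocyclopentyl]-3-methylbutyl}-2,4,6-trimethoxybenzene-1,3-dicarbaldehyde, via bis(chloromethoxymethyl)arene 39 (not isolated)
Conditions: Cl2CHOMe (6 equiv), TiCl4 (8 equiv), CH2Cl2, −78 → 0 °C; poured into ice-water
Reagents that add atoms: dichloromethyl methyl ether, COC(Cl)Cl; water, O
Why: Rieche formylation, in which the TiCl4-activated dichloromethyl ether attacks the only two free ring positions, each flanked by two methoxy groups, so regiochemistry is not in question; the three donors keep the ring reactive enough for the second substitution, the TiCl4-bound ketones are not enolised, and low temperature with a cold quench limits protonation of the cyclopropane.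

Step 28
Reactants: 40 the trimethoxy dialdehyde from step 27
Product: 41 5-{(1R)-1-[(1R,2R)-2-[(1R,3R)-2,2-dimethyl-3-(3-oxobutyl)cyclopropyl]-1-methyl-3-oxocyclopentyl]-3-methylbutyl}-2,4,6-trihydroxybenzene-1,3-dicarbaldehyde (target)
Conditions: 4-MeC6H4SLi (8 equiv; from 4-MeC6H4SH and n-BuLi), HMPA/toluene, 110 °C; then cold 1 M HCl
Reagents that add atoms: none
Why: Thiolate SN2 dealkylation, in which every OMe group lies ortho or para to both formyl groups and so is a vinylogous methyl ester with a good phenoxide leaving group for the soft, weakly basic thiolate, which should neither open the cyclopropane nor enolise the ketones to any extent; any equilibration at the ketone α-carbon ends at the trans arrangement already present.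

Compound list
1 | 3-methylbut-2-en-1-ol | CC(C)=CCO | starting material
2 | diketene | C=C1CC(=O)O1 | starting material
3 | 3-methylbut-2-en-1-yl 3-oxobutanoate | CC(C)=CCOC(=O)CC(C)=O | intermediate
4 | 3-methylbut-2-en-1-yl 2-diazo-3-oxobutanoate | CC(C)=CCOC(=O)C(=[N+]=[N-])C(C)=O | intermediate
5 | 3-methylbut-2-en-1-yl diazoacetate | CC(C)=CCOC(=O)C=[N+]=[N-] | intermediate
6 | (1R,5S)-6,6-dimethyl-3-oxabicyclo[3.1.0]hexan-2-one | O=C1[C@@H]2[C@H](CO1)C2(C)C | intermediate
7 | (1R,5S)-6,6-dimethyl-3-oxabicyclo[3.1.0]hexan-2-ol (anomers) | OC1[C@@H]2[C@H](CO1)C2(C)C | intermediate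
8 | (3E)-4-[(1R,3S)-3-(hydroxymethyl)-2,2-dimethylcyclopropyl]but-3-en-2-one | CC(=O)/C=C/[C@@H]1[C@H](CO)C1(C)C | intermediate
9 | 4-[(1R,3S)-3-(hydroxymethyl)-2,2-dimethylcyclopropyl]butan-2-one | CC(=O)CC[C@@H]1[C@H](CO)C1(C)C | intermediate
10 | {(1S,3R)-2,2-dimethyl-3-[2-(2-methyl-1,3-dioxolan-2-yl)ethyl]cyclopropyl}methanol | CC1(OCCO1)CC[C@@H]2[C@H](CO)C2(C)C | intermediate
11 | (1S,3R)-2,2-dimethyl-3-[2-(2-methyl-1,3-dioxolan-2-yl)ethyl]cyclopropane-1-carbaldehyde | CC1(OCCO1)CC[C@@H]2[C@H](C=O)C2(C)C | intermediate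
12 | 2-{2-[(1R,3S)-3-ethenyl-2,2-dimethylcyclopropyl]ethyl}-2-methyl-1,3-dioxolane | CC1(OCCO1)CC[C@@H]2[C@H](C=C)C2(C)C | intermediate
13 | 9-(2-{(1S,3R)-2,2-dimethyl-3-[2-(2-methyl-1,3-dioxolan-2-yl)ethyl]cyclopropyl}ethyl)-9-borabicyclo[3.3.1]nonane | CC1(OCCO1)CC[C@@H]2[C@H](CCB3C4CCCC3CCC4)C2(C)C | intermediate (not isolated)
14 | 2-{(1S,3R)-2,2-dimethyl-3-[2-(2-methyl-1,3-dioxolan-2-yl)ethyl]cyclopropyl}ethan-1-ol | CC1(OCCO1)CC[C@@H]2[C@H](CCO)C2(C)C | intermediate
15 | {(1S,3R)-2,2-dimethyl-3-[2-(2-methyl-1,3-dioxolan-2-yl)ethyl]cyclopropyl}acetaldehyde | CC1(OCCO1)CC[C@@H]2[C@H](CC=O)C2(C)C | intermediate (not isolated)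
16 | {(1S,3R)-2,2-dimethyl-3-[2-(2-methyl-1,3-dioxolan-2-yl)ethyl]cyclopropyl}acetic acid | CC1(OCCO1)CC[C@@H]2[C@H](CC(=O)O)C2(C)C | intermediate
17 | L-leucine | CC(C)C[C@H](N)C(=O)O | starting material
18 | (2S)-2-hydroxy-4-methylpentanoic acid | CC(C)C[C@H](O)C(=O)O | intermediate
19 | tert-butyl (2S)-2-hydroxy-4-methylpentanoate | CC(C)C[C@H](O)C(=O)OC(C)(C)C | intermediate
20 | tert-butyl (2S)-4-methyl-2-(trifluoromethylsulfonyloxy)pentanoate | CC(C)C[C@H](OS(=O)(=O)C(F)(F)F)C(=O)OC(C)(C)C | intermediate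
21 | 2-bromo-1,3,5-trimethoxybenzene | COc1cc(OC)c(Br)c(OC)c1 | starting material
22 | 2,4,6-trimethoxyphenylmagnesium bromide | COc1cc(OC)c([Mg]Br)c(OC)c1 | intermediate (not isolated)
23 | tert-butyl (2S)-4-methyl-2-(2,4,6-trimethoxyphenyl)pentanoate | CC(C)C[C@@H](c1c(OC)cc(OC)cc1OC)C(=O)OC(C)(C)C | intermediate
24 | (2S)-4-methyl-2-(2,4,6-trimethoxyphenyl)pentan-1-ol | CC(C)C[C@@H](c1c(OC)cc(OC)cc1OC)CO | intermediate
25 | (2S)-4-methyl-2-(2,4,6-trimethoxyphenyl)pentanal | CC(C)C[C@@H](c1c(OC)cc(OC)cc1OC)C=O | intermediate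
26 | 1,3,5-trimethoxy-2-[(3R)-5-methylhex-1-yn-3-yl]benzene | CC(C)C[C@@H](c1c(OC)cc(OC)cc1OC)C#C | intermediate
27 | dimethyl[(1E,3S)-2,5-dimethyl-3-(2,4,6-trimethoxyphenyl)hex-1-en-1-yl]alane | C[Al](C)/C=C(\C)[C@@H](CC(C)C)c1c(OC)cc(OC)cc1OC | intermediate (not isolated)
28 | lithium butyl(dimethyl)[(1E,3S)-2,5-dimethyl-3-(2,4,6-trimethoxyphenyl)hex-1-en-1-yl]alanate | [Li+].CCCC[Al-](C)(C)/C=C(\C)[C@@H](CC(C)C)c1c(OC)cc(OC)cc1OC | intermediate (not isolated)
29 | (2E,4R)-3,6-dimethyl-4-(2,4,6-trimethoxyphenyl)hept-2-en-1-ol | OC/C=C(\C)[C@@H](CC(C)C)c1c(OC)cc(OC)cc1OC | intermediate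
30 | ester of 16 with 29 | CC1(OCCO1)CC[C@@H]2[C@H](CC(=O)OC/C=C(\C)[C@@H](CC(C)C)c3c(OC)cc(OC)cc3OC)C2(C)C | intermediate
31 | lithium enolate of 30 (cyclopropyl cis to OLi) | [Li+].CC1(OCCO1)CC[C@@H]2[C@H](/C=C(\[O-])OC/C=C(\C)[C@@H](CC(C)C)c3c(OC)cc(OC)cc3OC)C2(C)C | intermediate (not isolated)
32 | (Z)-trimethylsilyl ketene acetal of 30 | CC1(OCCO1)CC[C@@H]2[C@H](/C=C(\O[Si](C)(C)C)OC/C=C(\C)[C@@H](CC(C)C)c3c(OC)cc(OC)cc3OC)C2(C)C | intermediate (not isolated)
33 | trimethylsilyl ester of 34 | CC1(OCCO1)CC[C@@H]2[C@H]([C@H]([C@](C)(C=C)[C@@H](CC(C)C)c3c(OC)cc(OC)cc3OC)C(=O)O[Si](C)(C)C)C2(C)C | intermediate (not isolated)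
34 | (2R,3R,4R)-2-{(1R,3R)-2,2-dimethyl-3-[2-(2-methyl-1,3-dioxolan-2-yl)ethyl]cyclopropyl}-3-ethenyl-3,6-dimethyl-4-(2,4,6-trimethoxyphenyl)heptanoic acid | CC1(OCCO1)CC[C@@H]2[C@H]([C@H]([C@](C)(C=C)[C@@H](CC(C)C)c3c(OC)cc(OC)cc3OC)C(=O)O)C2(C)C | intermediate
35 | corresponding (2R,3R,4R)-heptan-1-ol | CC1(OCCO1)CC[C@@H]2[C@H]([C@H]([C@](C)(C=C)[C@@H](CC(C)C)c3c(OC)cc(OC)cc3OC)CO)C2(C)C | intermediate
36 | corresponding (2R,3R,4R)-heptanal | CC1(OCCO1)CC[C@@H]2[C@H]([C@H]([C@](C)(C=C)[C@@H](CC(C)C)c3c(OC)cc(OC)cc3OC)C=O)C2(C)C | intermediate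
37 | (2R,3R)-2-{(1R,3R)-2,2-dimethyl-3-[2-(2-methyl-1,3-dioxolan-2-yl)ethyl]cyclopropyl}-3-methyl-3-[(1R)-3-methyl-1-(2,4,6-trimethoxyphenyl)butyl]cyclopentan-1-one | CC1(OCCO1)CC[C@@H]2[C@H]([C@H]3C(=O)CC[C@]3(C)[C@@H](CC(C)C)c4c(OC)cc(OC)cc4OC)C2(C)C | intermediate
38 | (2R,3R)-2-[(1R,3R)-2,2-dimethyl-3-(3-oxobutyl)cyclopropyl]-3-methyl-3-[(1R)-3-methyl-1-(2,4,6-trimethoxyphenyl)butyl]cyclopentan-1-one | CC(=O)CC[C@@H]1[C@H]([C@H]2C(=O)CC[C@]2(C)[C@@H](CC(C)C)c2c(OC)cc(OC)cc2OC)C1(C)C | intermediate
39 | 3,5-bis[chloro(methoxy)methyl] derivative of 38 | CC(=O)CC[C@@H]1[C@H]([C@H]2C(=O)CC[C@]2(C)[C@@H](CC(C)C)c2c(OC)c(C(Cl)OC)c(OC)c(C(Cl)OC)c2OC)C1(C)C | intermediate (not isolated)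
40 | trimethyl ether of the target (2,4,6-trimethoxybenzene-1,3-dicarbaldehyde) | CC(=O)CC[C@@H]1[C@H]([C@H]2C(=O)CC[C@]2(C)[C@@H](CC(C)C)c2c(OC)c(C=O)c(OC)c(C=O)c2OC)C1(C)C | intermediate
41 | CNP0217082.3 | CC(=O)CC[C@@H]1[C@H]([C@H]2C(=O)CC[C@]2(C)[C@@H](CC(C)C)c2c(O)c(C=O)c(O)c(C=O)c2O)C1(C)C | target

Total step count: 28. Longest linear sequence: 20 steps (steps 1–12, then 21–28). The leucine branch (steps 13–20) has 8 steps.

Steps most likely to fail

1. Step 16 (labelled step).
- What may go wrong: the doubly ortho-substituted arylzincate may attack the secondary carbon too slowly. Loss of triflic acid by elimination, or prior substitution by bromide ion (which would erode the configuration through a double inversion), could then take over.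
- Fallback: auxiliary-controlled alkylation instead of chiral-pool substitution, known chemistry throughout. It sets out from Grignard reagent 22 and comes back at alcohol 24.
- Reagent 22 opens oxirane (THF, 0 °C) to 2-(2,4,6-trimethoxyphenyl)ethan-1-ol F1.
- (n-Pr4N)RuO4 (cat.) with N-methylmorpholine N-oxide monohydrate oxidises this to (2,4,6-trimethoxyphenyl)acetic acid F2.
- Pivaloyl chloride/Et3N gives the mixed pivalic anhydride F3, which acylates (4S)-4-benzyl-1,3-oxazolidin-2-one (LiCl, Et3N) to (4S)-4-benzyl-3-[(2,4,6-trimethoxyphenyl)acetyl]-1,3-oxazolidin-2-one F4.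
- Evans alkylation (NaN(SiMe3)2, THF, −78 °C, 3-bromo-2-methylprop-1-ene) takes place on the chelated Z-enolate from the face away from the benzyl group. It gives (4S)-4-benzyl-3-[(2S)-4-methyl-2-(2,4,6-trimethoxyphenyl)pent-4-enoyl]-1,3-oxazolidin-2-one F5.
- LiBH4 removes the auxiliary to give (2S)-4-methyl-2-(2,4,6-trimethoxyphenyl)pent-4-en-1-ol F6, and H2 over Pd/C saturates the alkene to 24.

2. Step 22.
- What may go wrong: facial selectivity at the quaternary carbon may be poor, because the only control element on the allyl part is the neighbouring benzylic centre. Bond formation at the congested terminus may also be slow, and longer heating invites decay of the ketene acetal and a homo-1,5-hydrogen shift of its cis-alkyl vinylcyclopropane unit.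
- Fallback: 1,3-chirality transfer from a secondary carbinol instead of control by the neighbouring centre. It sets out from alkyne 26 (and acid 16) and comes back at acid 34.
- Alanate 28, made from 26 as in step 20, is quenched with acetaldehyde to give (3E,5R)-4,7-dimethyl-5-(2,4,6-trimethoxyphenyl)oct-3-en-2-ol as both carbinol epimers F7.
- DMP gives (3E,5R)-4,7-dimethyl-5-(2,4,6-trimethoxyphenyl)oct-3-en-2-one F8.
- Corey–Bakshi–Shibata reduction with the (S)-methyl oxazaborolidine and BH3·SMe2, the alkenyl group acting as the large group, gives (2R,3E,5R)-4,7-dimethyl-5-(2,4,6-trimethoxyphenyl)oct-3-en-2-ol F9.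
- Steglich esterification with 16 gives the (2R)-oct-3-en-2-yl ester F10.
- Ireland–Claisen rearrangement under the conditions of step 22 runs through the chair with the carbinol methyl group equatorial, since the axial placement suffers A1,3 strain with the alkene methyl group. The enolate carbon is therefore delivered to the required face, giving the (E)-prop-1-enyl analogue of 34, F11.
- Ethenolysis (ethene, second-generation Hoveyda–Grubbs catalyst, toluene, 40 °C) trims the propenyl group to the vinyl group of 34.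

3. Step 25.
- What may go wrong: decarbonylation of the acyl rhodium hydride and binding of the cationic rhodium to the electron-rich arene may outrun insertion of the neopentyl-type vinyl group, so that the catalyst dies as a carbonyl complex.
- Fallback: ring-closing metathesis instead of C–H activation. It sets out from aldehyde 36 and comes back at cyclopentanone 37.
- Vinylmagnesium bromide (THF, −78 °C) adds to 36 to give the divinyl carbinol (4R,5R,6R)-4-{(1R,3R)-2,2-dimethyl-3-[2-(2-methyl-1,3-dioxolan-2-yl)ethyl]cyclopropyl}-5-ethenyl-5,8-dimethyl-6-(2,4,6-trimethoxyphenyl)non-1-en-3-ol F12. Its carbinol epimers are of no consequence.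
- Second-generation Grubbs catalyst, RuCl2(PCy3)(SIMes)(=CHPh), in CH2Cl2 at 40 °C closes the cyclopent-2-en-1-ol F13.
- DMP gives the cyclopent-2-en-1-one F14, and copper hydride conjugate reduction as in step 7 gives 37.

Further compounds
F1 | step 16 | 2-(2,4,6-trimethoxyphenyl)ethan-1-ol | OCCc1c(OC)cc(OC)cc1OC
F2 | step 16 | (2,4,6-trimethoxyphenyl)acetic acid | OC(=O)Cc1c(OC)cc(OC)cc1OC
F3 | step 16 | 2,2-dimethylpropanoic (2,4,6-trimethoxyphenyl)acetic anhydride | CC(C)(C)C(=O)OC(=O)Cc1c(OC)cc(OC)cc1OC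
F4 | step 16 | (4S)-4-benzyl-3-[(2,4,6-trimethoxyphenyl)acetyl]-1,3-oxazolidin-2-one | O=C(Cc1c(OC)cc(OC)cc1OC)N1[C@@H](Cc2ccccc2)COC1=O
F5 | step 16 | (4S)-4-benzyl-3-[(2S)-4-methyl-2-(2,4,6-trimethoxyphenyl)pent-4-enoyl]-1,3-oxazolidin-2-one | C=C(C)C[C@@H](c1c(OC)cc(OC)cc1OC)C(=O)N1[C@@H](Cc2ccccc2)COC1=O
F6 | step 16 | (2S)-4-methyl-2-(2,4,6-trimethoxyphenyl)pent-4-en-1-ol | C=C(C)C[C@@H](c1c(OC)cc(OC)cc1OC)CO
F7 | step 22 | (3E,5R)-4,7-dimethyl-5-(2,4,6-trimethoxyphenyl)oct-3-en-2-ol (both carbinol epimers) | CC(O)/C=C(\C)[C@@H](CC(C)C)c1c(OC)cc(OC)cc1OC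
F8 | step 22 | (3E,5R)-4,7-dimethyl-5-(2,4,6-trimethoxyphenyl)oct-3-en-2-one | CC(=O)/C=C(\C)[C@@H](CC(C)C)c1c(OC)cc(OC)cc1OC
F9 | step 22 | (2R,3E,5R)-4,7-dimethyl-5-(2,4,6-trimethoxyphenyl)oct-3-en-2-ol | C[C@@H](O)/C=C(\C)[C@@H](CC(C)C)c1c(OC)cc(OC)cc1OC
F10 | step 22 | (2R,3E,5R)-4,7-dimethyl-5-(2,4,6-trimethoxyphenyl)oct-3-en-2-yl {(1S,3R)-2,2-dimethyl-3-[2-(2-methyl-1,3-dioxolan-2-yl)ethyl]cyclopropyl}acetate | CC1(OCCO1)CC[C@@H]2[C@H](CC(=O)O[C@H](C)/C=C(\C)[C@@H](CC(C)C)c3c(OC)cc(OC)cc3OC)C2(C)C
F11 | step 22 | (2R,3R,4R)-2-{(1R,3R)-2,2-dimethyl-3-[2-(2-methyl-1,3-dioxolan-2-yl)ethyl]cyclopropyl}-3,6-dimethyl-3-[(1E)-prop-1-en-1-yl]-4-(2,4,6-trimethoxyphenyl)heptanoic acid | CC1(OCCO1)CC[C@@H]2[C@H]([C@H]([C@](C)(/C=C/C)[C@@H](CC(C)C)c3c(OC)cc(OC)cc3OC)C(=O)O)C2(C)C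
F12 | step 25 | (4R,5R,6R)-4-{(1R,3R)-2,2-dimethyl-3-[2-(2-methyl-1,3-dioxolan-2-yl)ethyl]cyclopropyl}-5-ethenyl-5,8-dimethyl-6-(2,4,6-trimethoxyphenyl)non-1-en-3-ol (carbinol epimers) | CC1(OCCO1)CC[C@@H]2[C@H]([C@H]([C@](C)(C=C)[C@@H](CC(C)C)c3c(OC)cc(OC)cc3OC)C(O)C=C)C2(C)C
F13 | step 25 | (4R,5R)-5-{(1R,3R)-2,2-dimethyl-3-[2-(2-methyl-1,3-dioxolan-2-yl)ethyl]cyclopropyl}-4-methyl-4-[(1R)-3-methyl-1-(2,4,6-trimethoxyphenyl)butyl]cyclopent-2-en-1-ol (carbinol epimers) | CC1(OCCO1)CC[C@@H]2[C@H]([C@H]3C(O)C=C[C@]3(C)[C@@H](CC(C)C)c4c(OC)cc(OC)cc4OC)C2(C)C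
F14 | step 25 | (4R,5R)-5-{(1R,3R)-2,2-dimethyl-3-[2-(2-methyl-1,3-dioxolan-2-yl)ethyl]cyclopropyl}-4-methyl-4-[(1R)-3-methyl-1-(2,4,6-trimethoxyphenyl)butyl]cyclopent-2-en-1-one | CC1(OCCO1)CC[C@@H]2[C@H]([C@H]3C(=O)C=C[C@]3(C)[C@@H](CC(C)C)c4c(OC)cc(OC)cc4OC)C2(C)C
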